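Any substrate left over in this flask, charged with 1.05 equivalents of partner, has to be explained by partner going elsewhere.

    substrate + partner → mono adduct (k1 = 0.028 M⁻¹ s⁻¹)
    partner + mono adduct → double product (k2 = 0.016 M⁻¹ s⁻¹)
    partner + double product → tris adduct (k3 = 0.0023 M⁻¹ s⁻¹)
    partner → decomposed reagent (k4 = 0.022 s⁻¹)
    substrate ⇌ dormant form (K5 = 0.59, k5 = 0.0011 s⁻¹)

substrate 0.12 M; partner 0.126 M; time 20 h

1. the state of affairs at 20 h: stopped, and by what, or still going (the partner has run out first / it is still moving / all of the substrate has reacted)
2. how much of the substrate has reacted by 20 h
3. how much mono adduct there is at 20 h, in percent of the substrate charged

- what has gone from substrate into another species counts as reacted, even if it can come back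
- the reaction counts as stopped when no species that holds the substrate changes by six tenths of a point or more over the second half of the time
- run time (flask): 20 h

For the opposite outcome, coupling has to take the partner. At the start partner leaves by two paths, since no mono adduct or double product is charged. Decomposition runs at 0.022 s⁻¹. Coupling, pseudo-first-order in partner, runs at 0.00336 s⁻¹ with substrate as charged. The two paths draw level at a substrate concentration of 0.786 M, but this flask holds 0.12 M, a factor 6.5 short.

The half-life of partner by decomposition is 0.00875 h, shorter than the 0.055 h half-life of substrate by coupling with partner as charged and the 0.18 h forward half-life of substrate into dormant form. So substrate stays near its charge during the first partner half-life, and one ratio can be reckoned: 13.2%. This is the coupling share, the coupling rate over the sum of coupling and decomposition rates at the charged substrate.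

Scaled by the equivalents, it puts mono adduct near 13.9% of the substrate charged. The uncoupled substrate divides with dormant form by 0.59, and the relaxation half-life of 0.0650 h is short against 20 h, so this reckoning gives a conversion of 45.9%. Partner's half-life is also short against that time, so the expected end is: the partner has run out first.

The forecast, lower on mono adduct than this reckoning, reads the partner has run out first, 45.1% and 12.2%, on the grounds that “The partner decomposes within a few minutes, far faster than it couples”.

The flask gives the partner has run out first, with conversion 45.0% and mono adduct 12.1%. In this flask partner stands at 0% of its charge, and the largest change over the second half of the time is 0 percentage points. In this flask decomposed reagent at 0.110 M accounts for all but 12.5% of the partner charge over the whole run, while the coupling share of 13.2% was reckoned at the charged substrate. The neighbour flask charged with 0.032 M of partner has the same share by its formula, which gives 3.52% of the substrate charged, and at 20.0 h that neighbour holds mono adduct at 3.32%.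

(The constants used here are assumed; no experiment stands behind them.)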